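## Retrosynthetic overview

1. The carbinol stereocentre comes from an enantioselective CBS reduction of the 3-aroyl ketone in the last step, so nothing follows that could scramble it.
2. The exocyclic C5=C6 bond comes from a vinylogous Knoevenagel condensation with 3-bromo-4-hydroxybenzaldehyde, run in the same flask as the ring closure.
3. The C3=C4 bond and the aroyl C=O come from a ring-closing alkyne–carbonyl metathesis of an acyclic phenacyl arylpropiolate, which is an isomer of the 3-aroylbutenolide.
4. The ester comes from an arylpropiolic acid (aldehyde → alkyne → CO2) and a phenacyl bromide made from the acetophenone. No protecting groups are used.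
5. Ring order: the three arenes are bought. The γ-lactone and a four-membered oxete close together in one [2+2] event, then the oxete opens and leaves the butenolide as the only new ring.

Assumption: in the CBS transition state the twisted, doubly flanked butenolide is the large group and the flat aryl ring the small one; the Me-CBS enantiomer that furnishes the (S)-carbinol is the one used.

## Route

Step 1
Reactants: 1 3,5-dibromo-4-methoxybenzaldehyde
Product: 2 1,3-dibromo-5-ethynyl-2-methoxybenzene
Conditions: Ohira–Bestmann reagent (1.2 equiv), K2CO3 (2 equiv), MeOH, 0 °C to rt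
Reagents that add atoms: dimethyl (1-diazo-2-oxopropyl)phosphonate, CC(=O)C(=[N+]=[N-])P(=O)(OC)OC
Why: Seyferth–Gilbert homologation in the Ohira–Bestmann variant works well on this electron-poor, non-enolisable aldehyde, and the mild carbonate base leaves the aryl bromides and the methyl ether untouched.

Step 2
Reactants: 2 1,3-dibromo-5-ethynyl-2-methoxybenzene
Product: 3 3-(3,5-dibromo-4-methoxyphenyl)prop-2-ynoic acid
Conditions: CO2 (balloon), AgI (2 mol %), Cs2CO3 (1.5 equiv), DMF, 50 °C; then 1 M HCl, 0 °C
Reagents that add atoms: carbon dioxide, O=C=O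
Why: In this silver-catalysed C–H carboxylation of a terminal alkyne the silver acetylide inserts CO2, and the aryl bromides survive because no low-valent Pd or Ni and no organolithium is present.

Step 3
Reactants: 4 1-(3-bromo-4-hydroxyphenyl)ethan-1-one
Product: 5 2-bromo-1-(3-bromo-4-hydroxyphenyl)ethan-1-one
Conditions: CuBr2 (2.1 equiv), EtOAc/CHCl3 1:1, reflux
Reagents that add atoms: copper(II) bromide, Br[Cu]Br
Why: Heterogeneous CuBr2 α-brominates the enol of the aryl methyl ketone, and because no free Br2 builds up, the unprotected phenol ring is not brominated further.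

Step 4
Reactants: 3 3-(3,5-dibromo-4-methoxyphenyl)prop-2-ynoic acid; 5 2-bromo-1-(3-bromo-4-hydroxyphenyl)ethan-1-one
Product: 6 2-(3-bromo-4-hydroxyphenyl)-2-oxoethyl 3-(3,5-dibromo-4-methoxyphenyl)prop-2-ynoate
Conditions: KHCO3 (1.05 equiv), DMF, 0 °C to rt
Reagents that add atoms: none
Why: This is SN2 O-alkylation of a carboxylate (phenacyl ester formation), and bicarbonate deprotonates only the propiolic acid (pKa about 2.5) and not the bromophenol (pKa about 8.5), so the phenol needs no protection.

Step 5
Reactants: 6 2-(3-bromo-4-hydroxyphenyl)-2-oxoethyl 3-(3,5-dibromo-4-methoxyphenyl)prop-2-ynoate; 7 3-bromo-4-hydroxybenzaldehyde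
Product: 10 (5Z)-4-(3-bromo-4-hydroxyphenyl)-5-[(3-bromo-4-hydroxyphenyl)methylidene]-3-(3,5-dibromo-4-methoxybenzoyl)furan-2(5H)-one, via bicyclic oxete 8 (not isolated), via 3-aroylbutenolide 9 (not isolated)
Conditions: [IPrAu(MeCN)]SbF6 (5 mol %), DCE (0.05 M), 70 °C; then 7 (1.1 equiv), piperidine/AcOH (30 mol % each), 60 °C
Reagents that add atoms: none
Why: Proposed new method: cationic gold(I) π-activates the ynoate, whose β-carbon (made more electrophilic by the dibromoaryl group) is attacked by the electron-rich p-hydroxyaryl ketone oxygen; the α-aurated carbon then adds to the oxocarbenium carbon, so a formal intramolecular [2+2] closes the five-membered lactone and the four-membered oxete of 8 in the same event; strain-driven 4π ring opening of 8 transfers the oxygen and gives the tetrasubstituted enone 9 (ring-closing alkyne–carbonyl metathesis; the closest known type is the gold-, silver- or TfOH-catalysed alkyne–ketone metathesis of aryl-alkynyl ketones to 2-acylcycloalkenes, extended here to an ester-tethered ynoate); piperidinium acetate then drives the vinylogous Knoevenagel condensation of the acidic C5–H2 of 9 with 7, which gives only the Z-alkene because the E-isomer would clash with the C4 aryl group.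

Step 6
Reactants: 10 (5Z)-4-(3-bromo-4-hydroxyphenyl)-5-[(3-bromo-4-hydroxyphenyl)methylidene]-3-(3,5-dibromo-4-methoxybenzoyl)furan-2(5H)-one
Product: 11 (5Z)-4-(3-bromo-4-hydroxyphenyl)-5-[(3-bromo-4-hydroxyphenyl)methylidene]-3-[(S)-(3,5-dibromo-4-methoxyphenyl)(hydroxy)methyl]furan-2(5H)-one
Conditions: Me-CBS (0.5 equiv, one enantiomer, whichever gives (S)-11), BH3·SMe2 (3.5 equiv, covers the two phenols), THF, −30 °C; MeOH quench
Reagents that add atoms: none
Why: In this Corey–Bakshi–Shibata reduction the ketone binds the oxazaborolidine boron anti to the out-of-plane butenolide, and hydride goes to the Re face to set the (S)-carbinol; the reduction is strictly 1,2, and the enol-ester lactone, the hindered conjugated alkenes and the aryl bromides do not react with borane at −30 °C.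

## Compound list

1 | 3,5-dibromo-4-methoxybenzaldehyde | COc1c(Br)cc(C=O)cc1Br | starting material
2 | 1,3-dibromo-5-ethynyl-2-methoxybenzene | COc1c(Br)cc(C#C)cc1Br | intermediate
3 | 3-(3,5-dibromo-4-methoxyphenyl)prop-2-ynoic acid | COc1c(Br)cc(C#CC(=O)O)cc1Br | intermediate
4 | 1-(3-bromo-4-hydroxyphenyl)ethan-1-one | CC(=O)c1ccc(O)c(Br)c1 | starting material
5 | 2-bromo-1-(3-bromo-4-hydroxyphenyl)ethan-1-one | O=C(CBr)c1ccc(O)c(Br)c1 | intermediate
6 | 2-(3-bromo-4-hydroxyphenyl)-2-oxoethyl 3-(3,5-dibromo-4-methoxyphenyl)prop-2-ynoate | COc1c(Br)cc(C#CC(=O)OCC(=O)c2ccc(O)c(Br)c2)cc1Br | intermediate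
7 | 3-bromo-4-hydroxybenzaldehyde | O=Cc1ccc(O)c(Br)c1 | starting material
8 | 5-(3-bromo-4-hydroxyphenyl)-7-(3,5-dibromo-4-methoxyphenyl)-3,6-dioxabicyclo[3.2.0]hept-1(7)-en-2-one (racemic; its stereocentre is lost on ring opening; not isolated) | COc1c(Br)cc(C2=C3C(=O)OCC3(c4ccc(O)c(Br)c4)O2)cc1Br | intermediate
9 | 4-(3-bromo-4-hydroxyphenyl)-3-(3,5-dibromo-4-methoxybenzoyl)furan-2(5H)-one (not isolated) | COc1c(Br)cc(C(=O)C2=C(c3ccc(O)c(Br)c3)COC2=O)cc1Br | intermediate
10 | (5Z)-4-(3-bromo-4-hydroxyphenyl)-5-[(3-bromo-4-hydroxyphenyl)methylidene]-3-(3,5-dibromo-4-methoxybenzoyl)furan-2(5H)-one | COc1c(Br)cc(C(=O)C2=C(c3ccc(O)c(Br)c3)/C(=C/c3ccc(O)c(Br)c3)OC2=O)cc1Br | intermediate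
11 | (5Z)-4-(3-bromo-4-hydroxyphenyl)-5-[(3-bromo-4-hydroxyphenyl)methylidene]-3-[(S)-(3,5-dibromo-4-methoxyphenyl)(hydroxy)methyl]furan-2(5H)-one | COc1c(Br)cc([C@H](O)C2=C(c3ccc(O)c(Br)c3)/C(=C/c3ccc(O)c(Br)c3)OC2=O)cc1Br | target

## Step count and risks

Total step count: 6.
Longest linear sequence: 5 steps (1 → 2 → 3 → 6 → 10 → 11).

**Most likely to fail: step 5.** Alkyne–carbonyl metathesis has no precedent on an electron-poor, ester-tethered ynoate, and addition of a phenol O–H to the activated alkyne may compete. The fallback sets out from 6 and gives up the oxygen-transfer cyclisation. The triple bond is hydrated first (AgOTf 5 mol %, wet dioxane, 60 °C; water adds to the β-carbon) to give the β-keto ester 2-(3-bromo-4-hydroxyphenyl)-2-oxoethyl 3-(3,5-dibromo-4-methoxyphenyl)-3-oxopropanoate F1. Et3N in CH2Cl2 then closes the ring by intramolecular Knoevenagel condensation. The route is rejoined at 9, which is now isolated and condensed with 7 under piperidinium acetate to give 10.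

**Second: step 6.** Both ketone substituents are sp2 groups, so the ee may be moderate, and the hindered ketone may react slowly. The fallback sets out from 10 and replaces asymmetric induction by resolution with recycling. Luche reduction (NaBH4, CeCl3·7H2O, MeOH/THF, −40 °C) gives the racemic carbinol (5Z)-4-(3-bromo-4-hydroxyphenyl)-5-[(3-bromo-4-hydroxyphenyl)methylidene]-3-[(3,5-dibromo-4-methoxyphenyl)(hydroxy)methyl]furan-2(5H)-one F2. Kinetic resolution by hydrogen transfer to acetone with RuCl[(S,S)-TsDPEN](p-cymene)/KOtBu then oxidises the (R)-enantiomer back to 10, which is recycled. The unreacted (S)-enantiomer rejoins the route at 11.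

**Third: step 2.** Conversion may be incomplete, or the electron-poor arylpropiolate may lose CO2 again on work-up. The fallback sets out from 1, bypasses 2 and uses the classical cinnamic acid route. Knoevenagel–Doebner condensation with malonic acid (pyridine, cat. piperidine, 90 °C) gives (E)-3-(3,5-dibromo-4-methoxyphenyl)prop-2-enoic acid F3. Addition of Br2 in CHCl3 gives racemic erythro-2,3-dibromo-3-(3,5-dibromo-4-methoxyphenyl)propanoic acid F4. Double dehydrobromination with KOH in EtOH at reflux, followed by acidification, rejoins the route at 3.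

## Further compounds

F1 | step 5 | 2-(3-bromo-4-hydroxyphenyl)-2-oxoethyl 3-(3,5-dibromo-4-methoxyphenyl)-3-oxopropanoate | COc1c(Br)cc(C(=O)CC(=O)OCC(=O)c2ccc(O)c(Br)c2)cc1Br
F2 | step 6 | racemic (5Z)-4-(3-bromo-4-hydroxyphenyl)-5-[(3-bromo-4-hydroxyphenyl)methylidene]-3-[(3,5-dibromo-4-methoxyphenyl)(hydroxy)methyl]furan-2(5H)-one | COc1c(Br)cc(C(O)C2=C(c3ccc(O)c(Br)c3)/C(=C/c3ccc(O)c(Br)c3)OC2=O)cc1Br
F3 | step 2 | (E)-3-(3,5-dibromo-4-methoxyphenyl)prop-2-enoic acid | COc1c(Br)cc(/C=C/C(=O)O)cc1Br
F4 | step 2 | racemic erythro-2,3-dibromo-3-(3,5-dibromo-4-methoxyphenyl)propanoic acid | COc1c(Br)cc(C(Br)C(Br)C(=O)O)cc1Br
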